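**Retrosynthetic overview**

1. Feature: in the eleven-membered carbocycle (C1 quaternary, C2=C3 E, C4 acyloxy carbon, C5–C6 oxirane with the methyl on C5, C7, C8, C9(CH2OH)=C10, C11) the oxygenated carbon C4 sits alone between two alkenyl carbons, C3 and C5. At the ketone level it is therefore carbon monoxide, and cutting C3–C4 and C4–C5 opens the ring to one chain with an E-alkenylstannane at C3 and a Z-alkenyl iodide at C5.
2. Ring order: the eleven-membered ring is the only carbocycle and is closed in the key step as a cross-conjugated dienone. The oxirane comes last: C4 by oxazaborolidine reduction, C5/C6 by hydroxyl-directed epoxidation, then acylation with 3-methylbut-2-enoic acid and desilylation.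
3. Chain: C9=C10 by Horner–Wadsworth–Emmons union of a stannyl aldehyde (C1–C3, C10, C11, side chain) with an iodo phosphonate (C5–C9).
4. C1: Sharpless epoxidation of geraniol, then an aluminium-promoted 1,2-shift of the silyloxymethyl group, turns the epoxide configuration into the quaternary centre. Aldehyde to alkyne to E-stannane gives C2/C3; a one-carbon Wittig homologation gives C10.
5. Z-iodide: iodoethylidene Wittig reaction on a three-carbon aldehyde, carried out before the tin enters.

Key step: step 16

Assumption: ring atoms carry the locants C1 (quaternary carbon) to C11 of the overview throughout. In step 3 the silyloxymethyl group is taken to shift anti to the breaking C–O bond, as is the rule for this rearrangement, and this fixes L-(+)-diethyl tartrate in step 1. 3-[(tert-Butyldimethylsilyl)oxy]propanal is taken as a purchased material.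

**Route**

Step 1
Reactants: 1 geraniol
Product: 2 (2S,3S)-2,3-epoxygeraniol
Conditions: Ti(OiPr)4 (5 mol %), L-(+)-diethyl tartrate (7 mol %), t-BuOOH, 4 Å sieves, CH2Cl2, −20 °C
Reagents that add atoms: tert-butyl hydroperoxide, CC(C)(C)OO
Why: Sharpless asymmetric epoxidation of an E-trisubstituted primary allylic alcohol, in which the titanium tartrate complex with the L-(+)-ligand should deliver oxygen to the face of the 2,3-alkene that gives the (2S,3S)-oxirane, while the remote alkene, which cannot bind titanium, is left alone.

Step 2
Reactants: 2 (2S,3S)-2,3-epoxygeraniol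
Product: 3 tert-butyldimethylsilyl ether of 2
Conditions: TBSCl, imidazole, CH2Cl2, 0 °C → rt
Reagents that add atoms: tert-butyldimethylsilyl chloride, CC(C)(C)[Si](C)(C)Cl
Why: Routine silylation of a primary alcohol, needed because the silyloxymethyl group is the migrating group of step 3.

Step 3
Reactants: 3 epoxy silyl ether
Product: 4 (2S)-2-[(tert-butyldimethylsilyloxy)methyl]-2,6-dimethylhept-5-enal
Conditions: MeAl(OC6H2-4-Br-2,6-t-Bu2)2 (2 equiv, from Me3Al and the phenol), CH2Cl2, −78 °C
Reagents that add atoms: none
Why: Lewis-acid-promoted epoxy silyl ether rearrangement (semipinacol-type 1,2-shift), in which the bulky aluminium aryloxide opens the oxirane at its tertiary carbon and the silyloxymethyl group shifts to that carbon anti to the leaving oxygen, so that the oxirane configuration is passed on with inversion to the new quaternary carbon (the future C1, S in the target) and the former oxirane CH becomes the aldehyde.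

Step 4
Reactants: 4 quaternary β-silyloxy aldehyde
Product: 5 (2R)-1-(tert-butyldimethylsilyloxy)-2-ethynyl-2,6-dimethylhept-5-ene
Conditions: dimethyl (1-diazo-2-oxopropyl)phosphonate, K2CO3, MeOH, 0 °C → rt
Reagents that add atoms: dimethyl (1-diazo-2-oxopropyl)phosphonate, CC(=O)C(=[N+]=[N-])P(=O)(OC)OC
Why: Seyferth–Gilbert homologation with the Ohira–Bestmann reagent should turn the non-enolisable aldehyde into the terminal alkyne (future C2≡C3) under a mild base that leaves the silyl ether and the quaternary centre untouched.

Step 5
Reactants: 5 silyl ether alkyne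
Product: 6 (2R)-2-ethynyl-2,6-dimethylhept-5-en-1-ol
Conditions: Bu4NF, THF, 0 °C → rt
Reagents that add atoms: none
Why: Fluoride cleavage of a primary silyl ether, with nothing else in the molecule sensitive to fluoride.

Step 6
Reactants: 6 neopentyl-type alcohol
Product: 7 (2R)-2-ethynyl-2,6-dimethylhept-5-enal
Conditions: Dess–Martin periodinane, CH2Cl2, rt
Reagents that add atoms: none
Why: Dess–Martin oxidation of a primary alcohol to the aldehyde (the future C11), which has no α-hydrogen and so cannot epimerise or enolise.

Step 7
Reactants: 7 α-quaternary aldehyde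
Product: 8 (3S)-3-ethynyl-1-methoxy-3,7-dimethylocta-1,6-diene (mixture of enol ether geometries)
Conditions: MeOCH2PPh3Cl, KN(SiMe3)2, THF, 0 °C; then 7, 0 °C → rt
Reagents that add atoms: (methoxymethyl)triphenylphosphonium chloride, COC[P+](c1ccccc1)(c1ccccc1)c1ccccc1.[Cl-]
Why: Wittig methoxymethylenation adds the carbon that becomes C10, and the ylide is too weak a base to disturb the terminal alkyne.

Step 8
Reactants: 8 enol ether
Product: 9 (3S)-3-ethynyl-3,7-dimethyloct-6-enal
Conditions: 1 M aq. HCl, THF, 0 °C → rt
Reagents that add atoms: water, O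
Why: Acid hydrolysis of the enol ether completes the one-carbon homologation, since protonation of the electron-rich enol ether carbon is far faster than any reaction of the trisubstituted alkene or the alkyne and the hydrolysis can be stopped before the new aldehyde adds to the prenyl alkene.

Step 9
Reactants: 9 alkynyl aldehyde
Product: 10 (3S)-3,7-dimethyl-3-[(E)-2-(tributylstannyl)ethenyl]oct-6-enal
Conditions: Bu3SnH, PdCl2(PPh3)2 (2 mol %), THF, 0 °C
Reagents that add atoms: tributyltin hydride, CCCC[SnH](CCCC)CCCC
Why: Palladium-catalysed syn-hydrostannation should place tin on the terminal carbon because the internal one is shielded by the quaternary centre, giving the E-alkenylstannane without touching the saturated aldehyde, and it is run before any alkenyl iodide is present because palladium with Bu3SnH would reduce a C–I bond.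

Step 10
Reactants: 11 3-[(tert-butyldimethylsilyl)oxy]propanal
Product: 12 (Z)-tert-butyl[(4-iodopent-3-en-1-yl)oxy]dimethylsilane
Conditions: EtPPh3I, n-BuLi, THF, rt; I2, −78 °C; NaN(SiMe3)2, −20 °C; then 11, −78 → −20 °C
Reagents that add atoms: ethyltriphenylphosphonium iodide, CC[P+](c1ccccc1)(c1ccccc1)c1ccccc1.[I-]; iodine, II
Why: Iodoethylidene Wittig reaction (Stork–Zhao type), in which the unstabilised α-iodo ylide reacts under kinetic control through the cis-oxaphosphetane and should give the Z-2-iodoalkene with the chain (C7) cis to iodine.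

Step 11
Reactants: 12 Z-alkenyl iodide silyl ether
Product: 13 (Z)-5-bromo-2-iodopent-2-ene
Conditions: Ph3PBr2, CH2Cl2, 0 °C → rt
Reagents that add atoms: triphenylphosphine dibromide, Br[P+](c1ccccc1)(c1ccccc1)c1ccccc1.[Br-]
Why: Appel-type direct conversion of a primary silyl ether into the bromide through the alkoxyphosphonium ion, under neutral conditions that leave the alkenyl iodide and its geometry alone.

Step 12
Reactants: 14 triethyl phosphonoacetate; 13 (Z)-5-bromo-2-iodopent-2-ene
Product: 15 ethyl (5Z)-2-(diethoxyphosphoryl)-6-iodohept-5-enoate (racemic at C2)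
Conditions: NaH, DMF, 0 °C; then 13, 60 °C
Reagents that add atoms: none
Why: SN2 C-alkylation of the soft sodium phosphonoacetate anion by a primary bromide, which joins C9 to C8 and should run with little elimination.

Step 13
Reactants: 15 iodo phosphonate; 10 stannyl aldehyde
Product: 16 ethyl (2E,5S,6E)-2-[(3Z)-4-iodopent-3-en-1-yl]-5-methyl-5-(4-methylpent-3-en-1-yl)-7-(tributylstannyl)hepta-2,6-dienoate
Conditions: NaH, THF, 0 °C; then 10, 0 °C → rt; chromatographic removal of the 2Z isomer
Reagents that add atoms: none
Why: Horner–Wadsworth–Emmons olefination forms C9=C10 and should favour the isomer with the ester trans to the C11 chain, so that C8 and C11 are cis as the ring requires, while the stabilised carbanion leaves the C–Sn and C–I bonds alone and the minor geometric isomer is separated.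

Step 14
Reactants: 16 enoate
Product: 17 (2E,5S,6E)-2-[(3Z)-4-iodopent-3-en-1-yl]-5-methyl-5-(4-methylpent-3-en-1-yl)-7-(tributylstannyl)hepta-2,6-dien-1-ol
Conditions: i-Bu2AlH, CH2Cl2, −78 °C; aq. KNaC4H4O6
Reagents that add atoms: none
Why: 1,2-Reduction of the unsaturated ester by i-Bu2AlH at low temperature gives the allylic alcohol (the C9 hydroxymethyl group) without reaction at the alkenyl iodide, the alkenylstannane or the alkene geometry.

Step 15
Reactants: 17 allylic alcohol
Product: 18 acyclic E-alkenylstannane Z-alkenyl iodide, tert-butyldimethylsilyl ether of 17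
Conditions: TBSCl, imidazole, CH2Cl2, 0 °C → rt
Reagents that add atoms: tert-butyldimethylsilyl chloride, CC(C)(C)[Si](C)(C)Cl
Why: Routine silylation masks the C9 hydroxymethyl group, so that in step 18 only the C4 hydroxyl can direct the oxidant.

Step 16
Reactants: 18 acyclic stannane iodide; 19 carbon monoxide
Product: 22 (1S,2E,5Z,9E)-9-{[(tert-butyldimethylsilyl)oxy]methyl}-1,5-dimethyl-1-(4-methylpent-3-en-1-yl)cycloundeca-2,5,9-trien-4-one (overview locants), via alkenylpalladium iodide 20 (not isolated), via acylpalladium iodide 21 (not isolated)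
Conditions: Pd2(dba)3 (10 mol %), AsPh3 (80 mol %), CO (3 atm), THF, 50 °C, 18 added over 12 h (final 1 mM)
Reagents that add atoms: none
Why: Zerovalent palladium inserts into the C5–I bond with retention to give 20, carbon monoxide inserts to give the acyl complex 21 (new C4–C5 bond), the E-alkenylstannane at C3 transmetallates with retention, and reductive elimination forms C3–C4 and releases the dienone. The closest known reaction type is the carbonylative Stille coupling of alkenyl halides or triflates with alkenylstannanes, which has been used intramolecularly to close macrocyclic cross-conjugated dienones. The eleven-membered ring is closed end to end, by intramolecular transmetallation to a twelve-membered palladacycle and reductive elimination at C3–C4. No stereocentre is formed, C1 is untouched, and the 2E and 5Z geometries are carried through because both sp2 carbon–metal bonds react with retention. The step needs carbon monoxide insertion to come before transmetallation and ring closure to beat intermolecular coupling; the pressure of carbon monoxide with the weakly bound AsPh3, the greater strain of the ten-membered diene that direct coupling would have to form, and slow addition to high dilution should secure both.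

Step 17
Reactants: 22 eleven-membered dienone
Product: 23 (1S,4S,2E,5Z,9E)-9-{[(tert-butyldimethylsilyl)oxy]methyl}-1,5-dimethyl-1-(4-methylpent-3-en-1-yl)cycloundeca-2,5,9-trien-4-ol (overview locants)
Conditions: (R)-2-methyl-CBS-oxazaborolidine (1 equiv), catecholborane, toluene, −78 °C
Reagents that add atoms: none
Why: Corey–Bakshi–Shibata reduction, in which the α-methyl-branched alkenyl flank (C5) should act as the large and the unbranched E-alkenyl flank (C3) as the small ketone substituent, so that the (R)-oxazaborolidine delivers hydride to the face that gives the (4S)-alcohol, with catecholborane at low temperature avoiding conjugate reduction and hydroboration.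

Step 18
Reactants: 23 bis-allylic alcohol
Product: 24 (1S,4S,5S,6R,2E,9E)-9-{[(tert-butyldimethylsilyl)oxy]methyl}-5,6-epoxy-1,5-dimethyl-1-(4-methylpent-3-en-1-yl)cycloundeca-2,9-dien-4-ol (overview locants)
Conditions: VO(acac)2 (5 mol %), t-BuOOH, CH2Cl2, 0 °C
Reagents that add atoms: tert-butyl hydroperoxide, CC(C)(C)OO
Why: Hydroxyl-directed epoxidation, in which the vanadate ester of the C4 hydroxyl passes the peroxide oxygen to the electron-rich trisubstituted C5=C6 alkene in preference to the disubstituted C2=C3 alkene next to the quaternary carbon and to the unbound alkenes, and in which the C5 methyl group (A(1,2) strain) should favour the erythro, ring-cis epoxy alcohol, that is 5S,6R from 4S.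

Step 19
Reactants: 24 epoxy alcohol; 25 3-methylbut-2-enoic acid
Product: 26 (1S,4S,5R,6R,2E,9E)-9-{[(tert-butyldimethylsilyl)oxy]methyl}-5,6-epoxy-1,5-dimethyl-1-(4-methylpent-3-en-1-yl)cycloundeca-2,9-dien-4-yl 3-methylbut-2-enoate (overview locants)
Conditions: DCC, DMAP, CH2Cl2, 0 °C → rt
Reagents that add atoms: none
Why: Steglich esterification, in which the acylpyridinium ion acylates the hindered secondary alcohol with retention at C4 and without the strong base or acid that could open the oxirane or move the double bond of the acyl group.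

Step 20
Reactants: 26 silyl ether ester
Product: 27 target, (1S,4S,5R,6R,2E,9E)-5,6-epoxy-9-(hydroxymethyl)-1,5-dimethyl-1-(4-methylpent-3-en-1-yl)cycloundeca-2,9-dien-4-yl 3-methylbut-2-enoate (overview locants)
Conditions: Bu4NF, AcOH, THF, 0 °C → rt
Reagents that add atoms: none
Why: Fluoride desilylation buffered with acetic acid frees the primary allylic alcohol while keeping the medium too weakly basic for acyl migration or oxirane opening.

**Compound list**

1 | geraniol, (2E)-3,7-dimethylocta-2,6-dien-1-ol | CC(C)=CCC/C(C)=C/CO | starting material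
2 | (2S,3S)-2,3-epoxygeraniol | OC[C@@H]1O[C@@]1(C)CCC=C(C)C | intermediate
3 | tert-butyldimethylsilyl ether of 2 | CC(C)(C)[Si](C)(C)OC[C@@H]1O[C@@]1(C)CCC=C(C)C | intermediate
4 | (2S)-2-[(tert-butyldimethylsilyloxy)methyl]-2,6-dimethylhept-5-enal | O=C[C@@](C)(CCC=C(C)C)CO[Si](C)(C)C(C)(C)C | intermediate
5 | (2R)-1-(tert-butyldimethylsilyloxy)-2-ethynyl-2,6-dimethylhept-5-ene | C#C[C@@](C)(CCC=C(C)C)CO[Si](C)(C)C(C)(C)C | intermediate
6 | (2R)-2-ethynyl-2,6-dimethylhept-5-en-1-ol | C#C[C@@](C)(CCC=C(C)C)CO | intermediate
7 | (2R)-2-ethynyl-2,6-dimethylhept-5-enal | C#C[C@@](C)(CCC=C(C)C)C=O | intermediate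
8 | (3S)-3-ethynyl-1-methoxy-3,7-dimethylocta-1,6-diene (enol ether geometry mixed) | C#C[C@@](C)(CCC=C(C)C)C=COC | intermediate
9 | (3S)-3-ethynyl-3,7-dimethyloct-6-enal | C#C[C@@](C)(CCC=C(C)C)CC=O | intermediate
10 | (3S)-3,7-dimethyl-3-[(E)-2-(tributylstannyl)ethenyl]oct-6-enal | CCCC[Sn](CCCC)(CCCC)/C=C/[C@@](C)(CCC=C(C)C)CC=O | intermediate
11 | 3-[(tert-butyldimethylsilyl)oxy]propanal | O=CCCO[Si](C)(C)C(C)(C)C | starting material
12 | (Z)-tert-butyl[(4-iodopent-3-en-1-yl)oxy]dimethylsilane | C/C(I)=C/CCO[Si](C)(C)C(C)(C)C | intermediate
13 | (Z)-5-bromo-2-iodopent-2-ene | C/C(I)=C/CCBr | intermediate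
14 | triethyl phosphonoacetate | CCOC(=O)CP(=O)(OCC)OCC | starting material
15 | ethyl (5Z)-2-(diethoxyphosphoryl)-6-iodohept-5-enoate | CCOC(=O)C(CC/C=C(C)\I)P(=O)(OCC)OCC | intermediate
16 | ethyl (2E,5S,6E)-2-[(3Z)-4-iodopent-3-en-1-yl]-5-methyl-5-(4-methylpent-3-en-1-yl)-7-(tributylstannyl)hepta-2,6-dienoate | CCCC[Sn](CCCC)(CCCC)/C=C/[C@@](C)(CCC=C(C)C)C/C=C(C(=O)OCC)\CC/C=C(C)\I | intermediate
17 | (2E,5S,6E)-2-[(3Z)-4-iodopent-3-en-1-yl]-5-methyl-5-(4-methylpent-3-en-1-yl)-7-(tributylstannyl)hepta-2,6-dien-1-ol | CCCC[Sn](CCCC)(CCCC)/C=C/[C@@](C)(CCC=C(C)C)C/C=C(CO)\CC/C=C(C)\I | intermediate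
18 | tert-butyldimethylsilyl ether of 17 (acyclic E-alkenylstannane Z-alkenyl iodide) | CCCC[Sn](CCCC)(CCCC)/C=C/[C@@](C)(CCC=C(C)C)C/C=C(CO[Si](C)(C)C(C)(C)C)\CC/C=C(C)\I | intermediate
19 | carbon monoxide | [C-]#[O+] | starting material
20 | alkenylpalladium iodide from 18, bis(triphenylarsine) complex (not isolated) | CCCC[Sn](CCCC)(CCCC)/C=C/[C@@](C)(CCC=C(C)C)C/C=C(CO[Si](C)(C)C(C)(C)C)\CC/C=C(C)\[Pd](I)([As](c1ccccc1)(c1ccccc1)c1ccccc1)[As](c1ccccc1)(c1ccccc1)c1ccccc1 | intermediate
21 | acylpalladium iodide from 20 and carbon monoxide, bis(triphenylarsine) complex (not isolated) | CCCC[Sn](CCCC)(CCCC)/C=C/[C@@](C)(CCC=C(C)C)C/C=C(CO[Si](C)(C)C(C)(C)C)\CC/C=C(C)\C(=O)[Pd](I)([As](c1ccccc1)(c1ccccc1)c1ccccc1)[As](c1ccccc1)(c1ccccc1)c1ccccc1 | intermediate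
22 | eleven-membered C4 dienone | CC(C)=CCC[C@]1(C)/C=C/C(=O)/C(C)=C\CC/C(CO[Si](C)(C)C(C)(C)C)=C\C1 | intermediate
23 | (4S)-dienol | CC(C)=CCC[C@]1(C)/C=C/[C@H](O)/C(C)=C\CC/C(CO[Si](C)(C)C(C)(C)C)=C\C1 | intermediate
24 | (4S,5S,6R)-epoxy alcohol | CC(C)=CCC[C@]1(C)/C=C/[C@H](O)[C@]2(C)O[C@@H]2CC/C(CO[Si](C)(C)C(C)(C)C)=C\C1 | intermediate
25 | 3-methylbut-2-enoic acid | CC(C)=CC(=O)O | starting material
26 | silyl-protected 3-methylbut-2-enoate | CC(C)=CCC[C@]1(C)/C=C/[C@H](OC(=O)C=C(C)C)[C@]2(C)O[C@@H]2CC/C(CO[Si](C)(C)C(C)(C)C)=C\C1 | intermediate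
27 | CNP0318149.1 | CC(C)=CCC[C@]1(C)/C=C/[C@H](OC(=O)C=C(C)C)[C@]2(C)O[C@@H]2CC/C(CO)=C\C1 | target

**Step count**

Total: 20 steps. Longest linear sequence: 17 steps (steps 1–9 and 13–20); steps 10–12 build the iodo phosphonate.

**Steps most likely to fail**

Step 16. The alkenylstannane may transmetallate onto the alkenylpalladium iodide before carbon monoxide has inserted, giving direct coupling to a ten-membered diene, or intermolecular coupling may outrun closure of the strained ring. The fallback separates the two bond formations. It sets out from 18: iodine–lithium exchange with t-BuLi in Et2O at −78 °C, which is much faster than tin–lithium exchange, followed by CO2, would give the (2Z)-carboxylic acid F1 with the C4–C5 bond already in place. 1-Chloro-N,N,2-trimethylprop-1-en-1-amine in CH2Cl2 would turn it into the acid chloride F2 under neutral conditions. Slow addition of F2 to Pd2(dba)3 and tri(2-furyl)phosphine in THF under a balloon of carbon monoxide (to hold back decarbonylation) would then close the ring by intramolecular acylative Stille coupling. The fallback comes back to the route at 22.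

Step 17. The preferred conformation of the macrocycle, not the oxazaborolidine, may decide which carbonyl face takes up hydride, or the two alkenyl flanks may not be told apart, so that facial selectivity is poor or reversed. The fallback gives up reagent control. It sets out from 22: Luche reduction (NaBH4, CeCl3·7H2O, MeOH, −78 °C) would give 23 together with the C4-epimeric dienol F3, the two would be separated by chromatography, and F3 would be returned to 22 with MnO2 in CH2Cl2 and reduced again. The fallback comes back to the route at 23.

Step 18. Oxygen may be delivered to the wrong face of C5=C6 relative to the C4 hydroxyl (threo in place of erythro), if in the reacting ring conformer the exposed alkene face is not the one reached from the (4S)-vanadate. The fallback uses the other C4 epimer to reach the right oxirane and then inverts C4. It sets out from 22: reduction with (S)-2-methyl-CBS-oxazaborolidine and catecholborane would give the C4-epimeric dienol F3 on purpose. Epoxidation with VO(acac)2 and t-BuOOH, with the same threo preference, would then place the oxirane on the required face and give the threo epoxy alcohol F4 (4R,5S,6R). Mitsunobu esterification of F4 with 25 (PPh3, diisopropyl azodicarboxylate, toluene, 0 °C) would invert C4. The fallback comes back to the route at 26.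

**Further compounds**

F1 | step 16 | (2Z,6E,9S,10E)-6-{[(tert-butyldimethylsilyl)oxy]methyl}-2,9-dimethyl-9-(4-methylpent-3-en-1-yl)-11-(tributylstannyl)undeca-2,6,10-trienoic acid | CCCC[Sn](CCCC)(CCCC)/C=C/[C@@](C)(CCC=C(C)C)C/C=C(CO[Si](C)(C)C(C)(C)C)\CC/C=C(C)\C(O)=O
F2 | step 16 | acid chloride of F1 | CCCC[Sn](CCCC)(CCCC)/C=C/[C@@](C)(CCC=C(C)C)C/C=C(CO[Si](C)(C)C(C)(C)C)\CC/C=C(C)\C(Cl)=O
F3 | step 17 | (4R)-dienol, C4 epimer of 23 | CC(C)=CCC[C@]1(C)/C=C/[C@@H](O)/C(C)=C\CC/C(CO[Si](C)(C)C(C)(C)C)=C\C1
F4 | step 18 | (4R,5S,6R)-epoxy alcohol, C4 epimer of 24 | CC(C)=CCC[C@]1(C)/C=C/[C@@H](O)[C@]2(C)O[C@@H]2CC/C(CO[Si](C)(C)C(C)(C)C)=C\C1
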